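## Structural features

The target is a single carbocycle, a cyclohexene (C1–C6) whose trisubstituted C1=C2 alkene carries the exocyclic benzoyloxymethyl carbon C7 on C1. The four sp3 ring carbons C3–C6 are contiguous, oxygenated stereocenters, all R. C3 (OMe) and C4 (OH) are cis, C4 and C5 (OBz) are trans, and C5 and C6 (OH) are cis, so O3/O4 lie on one face and O5/O6 on the other. C3–OMe and C6–OH are allylic and ionisable under strong acid. Both benzoates are base-labile, and the secondary benzoate on O5 sits between two free hydroxyls (O6 cis, O4 trans) to which it can migrate. The real difficulty is to tell four neighbouring secondary oxygens apart (methyl, H, benzoyl, H) while fixing their relative and absolute configuration. In the likely half-chair, O4 and O5 are equatorial and O3 and O6 pseudoaxial, O6 being further shielded by the C1 substituent, which is what allows O5 to be addressed last. The key step exploits the 1,4-relationship across the ring between C1 (with C7) and C4 (with O4): C7 and O4 become the C(=O)–O unit of a 2-pyrone whose ring carbons are C1–C4, and the cis-5,6-diol becomes a cis-enediol ketal.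

## Logic of the disconnections

14 ⇒ 12. The O5–C(=O)Ph bond is cut last, because this ester is the one prone to migration. O5 is the equatorial member of the cis-5,6-diol and can be activated through a tin acetal (13). The gain is a triol with no protecting group on O4. The demand is monoacylation at O5 in the presence of O4–H and O6–H.

12 ⇒ 11 ⇒ 10. The 5,6-diol is returned to its acetonide and the O7–C(=O)Ph bond is cut. While O5 and O6 are tied in the ketal, O7 is the only primary hydroxyl. The demand is acylation of a primary allylic alcohol in preference to the hindered secondary O4–H of 10.

10 ⇒ 9. C7 is raised to the ester oxidation level. The ester is what a lactone leaves behind and is what polarises the allyl system in the preceding step. The demand is clean 1,2-reduction.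

9 ⇒ 8. The C3–OMe bond is cut and C3 is reconnected to O4 as an epoxide. O4 then dictates the configuration of C3, and O3 (methyl) is distinguished from O4 (H) without any protecting group. The demand is substitution at C3 with overall retention, and at C3 rather than C1.

8 ⇒ 6 (through 7). O4 is reconnected to C7 as a lactone, the alkene is moved to C2=C3 and a bromide is placed on C1. This is the retron of an alkoxide SN2′ closure. The gain is a rigid bicycle in which C7 and O4 are held on one face. The demand is that methoxide opens the lactone without attacking 8 afterwards. The acetonide is kept because a free O5 would allow epoxide migration under base.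

6 ⇒ 5. The single enantiomer is taken from the racemate. Both cycloaddition partners are achiral, and a pyrone with a single Lewis-basic site offers no dependable handle for catalytic enantiocontrol. Resolution is therefore placed at the earliest, rigid, bromine-bearing stage. The demand is a preparative enantiomer separation, and half of the material is lost.

5 ⇒ 4 + 3. The C1–C6 and C4–C5 bonds are cut in a retro-[4+2]. The ring and the relative configuration of C1, C4, C5 and C6 come from two flat components. The demand is endo selectivity and survival of the CO2 bridge. The precursor pair is kept as it stands. The changes lie downstream: O7 is benzoylated before the ketal is removed, and O5 is acylated under tin direction, so that protection and deprotection of O4 are saved.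

3 ⇒ 2 ⇒ 1. The enol ether double bond comes from C–Cl/C–H elimination and the C–Cl bond from a C–H bond α to oxygen. The demand is removal of the volatile 3 from the base as it forms.

## Other disconnections considered

Alternative 1: The cut is the C1–C6 ring bond.
- **Forward step:** The acyclic (Z)-iodoalkenal A2 is built from D-arabinose A3, so that C5, C4 and C3 of the target are C2, C3 and C4 of the sugar. CrCl2 with catalytic NiCl2 in DMF would convert it into a vinylchromium species that adds to the C6 aldehyde (Nozaki–Hiyama–Kishi) and closes the cyclohexene to A1. Oxidative removal of the 4-methoxybenzyl ether would then finish the synthesis.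
- **In favour:** Three stereocenters and the absolute configuration come from the chiral pool, which is better than the chosen plan with its resolution. All four oxygens are differentiated before the ring closes, so no late regioselective benzoylation is needed, which is also better.
- **Against:** A2 requires a long protecting-group sequence on A3 and a stereodefined trisubstituted (Z)-vinyl iodide. Its α-benzoyloxy aldehyde is prone to epimerisation and β-elimination. The C6 stereocenter is created in the closure with no built-in guarantee of the cis relation to O5, and CrCl2 is needed in excess.
- **Comparison:** On structure, the alternative forms one C–C bond and one stereocenter in its key step, against two C–C bonds and four stereocenters (relative only) in the chosen plan. On mechanism, a polar organometallic addition is about as dependable as the cycloaddition but less stereo-determined. On step economy the alternative is expected to be clearly longer.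

Alternative 2: The cut is the C5–O and C6–O bonds, back to bromobenzene A4.
- **Forward step:** Whole cells expressing toluene dioxygenase would add dioxygen to one face of A4 and give the diene diol A5 as one enantiomer. The C–Br carbon is C1 and the remaining alkenes are C1=C2 and C3=C4.
- **In favour:** The enzyme sets the absolute configuration of C5 and C6, which is better than the chosen plan. The bromide is the handle for C7. After ketalisation the distal C3=C4 alkene is the more electron-rich and is attacked anti to the ketal, the face that O3/O4 need. Methoxycarbonylation and anti epoxidation could even intercept compound 8 of the chosen route without a resolution and in fewer steps, which is better on both counts.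
- **Against:** The diene ketals dimerise readily and must be processed quickly. A fermentation is needed unless A5 is bought. From 8 onward the same late problems remain, so nothing is gained there.
- **Comparison:** On structure, no ring and no C–C bond are formed in the key step, since the ring is that of the arene. On mechanism, enzymatic syn dihydroxylation gives absolute control where the pericyclic step gives only relative control. On step economy the alternative is equal or better.

Alternative 3: The cut is the C4–O and C5–O bonds of an epoxide on the quinone monoketal A6.
- **Forward step:** The sodium salt of trityl hydroperoxide, bound to a chiral tartrate ester, would add to C4 of the unsubstituted enone, and the enolate would close on oxygen to give A7. Benzoate opening at C5, reduction of the C6 ketone and reductive cleavage of the ketal to the C3 methyl ether would follow.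
- **In favour:** The absolute configuration is set by the reagent in the key step, which is better than the chosen plan. All carbons and the O7 benzoate are present from the start. The C4/C5 trans relation follows from epoxide opening with inversion, which is as reliable as the endo rule.
- **Against:** The regiochemistry of the benzoate opening is uncertain, as is the facial course of the C6 reduction. Above all, one ketal oxygen must become a single C3 epimer through an allylic oxocarbenium ion with little facial bias. The chosen plan is better here, because C3 is set stereospecifically from O4.
- **Comparison:** On structure, no C–C bond is formed. On mechanism, the conjugate addition with ring closure is well matched to the substrate. On step economy the alternative could be shorter, but only if the ketal reduction is selective.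

Key step: step 3

Remark: 3-bromo-2H-pyran-2-one (4) is taken from commercial supply.
Remark: the bicyclic lactone of the key step was checked against the target and needs no correction. O4 and the C7 bridge lie on one face and O5/O6 on the other, and the antipode drawn is the one required. Compound 5 is racemic; 6 and all later compounds are single enantiomers. Ring positions in the names follow the target numbering.

## Route

Step 1
Reactants: 1 2,2-dimethyl-1,3-dioxolane
Product: 2 4-chloro-2,2-dimethyl-1,3-dioxolane (racemic)
Conditions: SO2Cl2 (1.0 equiv), AIBN (cat.), PhCF3, 70 °C, N2 sweep; distillation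
Reagents that add atoms: sulfuryl chloride, O=S(=O)(Cl)Cl
Why: Radical-chain chlorination α to oxygen, the reaction type that converts ethylene carbonate into its monochloride; the ketal carbon bears no hydrogen, so the ring CH2 groups are the only activated C–H bonds, and the racemic stereocenter disappears in step 2.

Step 2
Reactants: 2 4-chloro-2,2-dimethyl-1,3-dioxolane
Product: 3 2,2-dimethyl-1,3-dioxole
Conditions: KOt-Bu (1.2 equiv), tetraglyme, 0 → 50 °C, product distilled out under reduced pressure into a cold trap
Reagents that add atoms: none
Why: E2 dehydrochlorination of an α-chloro ether to the enol ether with a hindered base, as in the preparation of vinylene carbonate from its chloro precursor; continuous removal of the volatile product protects it from the base.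

Step 3
Reactants: 4 3-bromo-2H-pyran-2-one; 3 2,2-dimethyl-1,3-dioxole
Product: 5 rac-(1R*,4R*,5S*,6S*)-4-bromo-5,6-(isopropylidenedioxy)-2-oxabicyclo[2.2.2]oct-7-en-3-one (endo adduct, dioxolane anti to the lactone bridge)
Conditions: 3 (3.0 equiv), 2,6-di-tert-butyl-4-methylphenol (cat.), toluene, 90 °C, sealed tube
Reagents that add atoms: none
Why: Concerted, asynchronous [4+2] cycloaddition with inverse electron demand, the HOMO of the enediol ketal 3 meeting the LUMO of the bromopyrone 4, with the bond to the pyrone carbon next to the ring oxygen (the future C4–C5 bond) probably running ahead. The closest known reaction type is the thermal or high-pressure addition of 3-bromo-2-pyrone to enol ethers, which stops at the bridged lactone. The one ring closed is the carbocycle, formed intermolecularly and suprafacially on both partners across the pyrone termini (C1–C6 and C4–C5), and the same event leaves the former C(=O)–O unit as the two-atom bridge of a bicyclo[2.2.2]octene. C1 and C4 are bridgeheads, so their relative configuration is fixed by the bridge; C5 and C6 are cis because both bonds form on one face of the ring-constrained Z alkene. The C4/C5 trans relation comes from the endo transition state, in which the dioxole oxygens lie under the diene and end anti to the lactone bridge. The selectivity needed is endo over exo; it should be secured by secondary overlap between the oxygen atoms of 3 and the central diene carbons, any exo isomer being removed by chromatography, while regiochemistry is no issue because 3 is mirror-symmetric. The temperature is held below that of cycloreversion with loss of CO2, and the excess of 3 offsets its volatility. Nothing in the substrates controls absolute configuration, so 5 forms as a racemate and the antipode is selected in step 4.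

Step 4
Reactants: 5 rac-endo adduct
Product: 6 (1R,4R,5S,6S)-4-bromo-5,6-(isopropylidenedioxy)-2-oxabicyclo[2.2.2]oct-7-en-3-one
Conditions: preparative supercritical-fluid chromatography, amylose tris(3,5-dimethylphenylcarbamate) on silica, CO2/i-PrOH, 35 °C
Reagents that add atoms: none
Why: Chromatographic resolution of enantiomers on a polysaccharide chiral stationary phase, well suited to a rigid, compact bicyclic lactone; no stereocenter is formed, and the antipode taken on should be assigned by anomalous X-ray scattering of the bromine atom.

Step 5
Reactants: 6 (1R,4R,5S,6S)-bromolactone
Product: 8 methyl (3R,4R,5R,6R)-3,4-epoxy-5,6-(isopropylidenedioxy)cyclohex-1-ene-1-carboxylate (epoxide anti to the acetonide), via ring-opened bromo alkoxide 7 (not isolated)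
Conditions: NaOMe (1.05 equiv), MeOH, −20 → 0 °C; NH4Cl (aq)
Reagents that add atoms: sodium methoxide, [Na+].[O-]C
Why: Acyl substitution by methoxide opens the strained bridged lactone, and the C4 alkoxide so released closes onto C3 with allylic expulsion of the tertiary bromide (intramolecular SN2′), giving the conjugated C1=C2 ester. The epoxide oxygen is the former lactone oxygen and stays on its face, so C4, C5 and C6 are untouched and C3 is set by O4.

Step 6
Reactants: 8 epoxy enoate
Product: 9 methyl (3R,4R,5S,6R)-4-hydroxy-3-methoxy-5,6-(isopropylidenedioxy)cyclohex-1-ene-1-carboxylate
Conditions: Pd(PPh3)4 (5 mol %), B(OMe)3 (2.0 equiv), THF, 25 °C; NaHCO3 (aq)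
Reagents that add atoms: trimethyl borate, COB(OC)OC
Why: Zerovalent palladium ionises the allylic C3–O bond with inversion; the C4 alkoxide binds boron, and the borate passes methoxide to C3 of the π-allyl unit on the face away from palladium, which is the face of O4 (net retention, C3/C4 cis). This is the palladium-catalysed alkoxy substitution of γ,δ-epoxy-α,β-unsaturated esters with trialkyl borates, and delivery from O4 confines attack to C3.

Step 7
Reactants: 9 hydroxy methoxy ester
Product: 10 (3R,4R,5S,6R)-1-(hydroxymethyl)-3-methoxy-5,6-(isopropylidenedioxy)cyclohex-1-en-4-ol
Conditions: i-Bu2AlH (3.5 equiv), CH2Cl2, −78 → −20 °C; potassium sodium tartrate (aq)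
Reagents that add atoms: none
Why: 1,2-Reduction of the conjugated ester to the allylic alcohol by an aluminium hydride; the free hydroxyl only consumes one equivalent, and ketal, methyl ether and stereocenters are inert.

Step 8
Reactants: 10 diol
Product: 11 [(3R,4R,5S,6R)-4-hydroxy-3-methoxy-5,6-(isopropylidenedioxy)cyclohex-1-en-1-yl]methyl benzoate
Conditions: BzCl (1.05 equiv), 2,4,6-collidine, CH2Cl2, −40 → −20 °C
Reagents that add atoms: benzoyl chloride, O=C(Cl)c1ccccc1
Why: Kinetically selective acylation of the primary allylic hydroxyl; the secondary C4 hydroxyl is flanked by the methoxy group and the ketal and should not compete at low temperature with one equivalent of acid chloride.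

Step 9
Reactants: 11 monobenzoate acetonide
Product: 12 [(3R,4S,5R,6R)-4,5,6-trihydroxy-3-methoxycyclohex-1-en-1-yl]methyl benzoate
Conditions: AcOH/H2O (4:1), 45 °C
Reagents that add atoms: none
Why: Acid-catalysed hydrolysis of the cis-fused isopropylidene ketal; aqueous acetic acid is too weak to ionise the allylic ether or alcohol and leaves the benzoate intact.

Step 10
Reactants: 12 triol monobenzoate
Product: 14 [(3R,4R,5R,6R)-5-(benzoyloxy)-4,6-dihydroxy-3-methoxycyclohex-1-en-1-yl]methyl benzoate (target), via 5,6-O-dibutylstannylene acetal 13 (not isolated)
Conditions: Bu2SnO (1.1 equiv), toluene, reflux, azeotropic removal of water; then BzCl (1.05 equiv), 0 °C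
Reagents that add atoms: benzoyl chloride, O=C(Cl)c1ccccc1; dibutyltin oxide, CCCC[Sn](=O)CCCC (its tin is held only in 13)
Why: Stannylene-acetal-directed monoacylation: tin bridges the cis-5,6-diol and raises the nucleophilicity of the equatorial O5, while the pseudoaxial allylic O6 beside the C1 substituent and the trans-disposed O4 stay free. This is the selectivity pattern of triols that contain a cis-diol, where the middle, equatorial oxygen is acylated; no stereocenter is affected.

## Compound list

1 | 2,2-dimethyl-1,3-dioxolane | CC1(C)OCCO1 | starting material
2 | 4-chloro-2,2-dimethyl-1,3-dioxolane (racemic) | CC1(C)OCC(Cl)O1 | intermediate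
3 | 2,2-dimethyl-1,3-dioxole | CC1(C)OC=CO1 | intermediate
4 | 3-bromo-2H-pyran-2-one | O=C1OC=CC=C1Br | starting material
5 | rac-(1R*,4R*,5S*,6S*)-4-bromo-5,6-(isopropylidenedioxy)-2-oxabicyclo[2.2.2]oct-7-en-3-one (racemate; the SMILES shows the enantiomer carried on) | O=C1O[C@@H]2C=C[C@@]1(Br)[C@H]1OC(C)(C)O[C@@H]21 | intermediate
6 | (1R,4R,5S,6S)-4-bromo-5,6-(isopropylidenedioxy)-2-oxabicyclo[2.2.2]oct-7-en-3-one | O=C1O[C@@H]2C=C[C@@]1(Br)[C@H]1OC(C)(C)O[C@@H]21 | intermediate
7 | methyl (1R,4R,5S,6S)-1-bromo-4-hydroxy-5,6-(isopropylidenedioxy)cyclohex-2-ene-1-carboxylate (present as its sodium alkoxide, not isolated) | COC(=O)[C@@]1(Br)C=C[C@@H](O)[C@@H]2OC(C)(C)O[C@H]12 | intermediate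
8 | methyl (3R,4R,5R,6R)-3,4-epoxy-5,6-(isopropylidenedioxy)cyclohex-1-ene-1-carboxylate | COC(=O)C1=C[C@H]2O[C@H]2[C@@H]2OC(C)(C)O[C@H]12 | intermediate
9 | methyl (3R,4R,5S,6R)-4-hydroxy-3-methoxy-5,6-(isopropylidenedioxy)cyclohex-1-ene-1-carboxylate | COC(=O)C1=C[C@@H](OC)[C@@H](O)[C@@H]2OC(C)(C)O[C@H]12 | intermediate
10 | (3R,4R,5S,6R)-1-(hydroxymethyl)-3-methoxy-5,6-(isopropylidenedioxy)cyclohex-1-en-4-ol | OCC1=C[C@@H](OC)[C@@H](O)[C@@H]2OC(C)(C)O[C@H]12 | intermediate
11 | [(3R,4R,5S,6R)-4-hydroxy-3-methoxy-5,6-(isopropylidenedioxy)cyclohex-1-en-1-yl]methyl benzoate | O=C(OCC1=C[C@@H](OC)[C@@H](O)[C@@H]2OC(C)(C)O[C@H]12)c1ccccc1 | intermediate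
12 | [(3R,4S,5R,6R)-4,5,6-trihydroxy-3-methoxycyclohex-1-en-1-yl]methyl benzoate | O=C(OCC1=C[C@@H](OC)[C@@H](O)[C@H](O)[C@@H]1O)c1ccccc1 | intermediate
13 | 5,6-O-dibutylstannylene acetal of 12 (not isolated) | O=C(OCC1=C[C@@H](OC)[C@@H](O)[C@@H]2O[Sn](CCCC)(CCCC)O[C@H]12)c1ccccc1 | intermediate
14 | [(3R,4R,5R,6R)-5-(benzoyloxy)-4,6-dihydroxy-3-methoxycyclohex-1-en-1-yl]methyl benzoate | CO[C@@H]1C=C(COC(=O)c2ccccc2)[C@@H](O)[C@@H](OC(=O)c2ccccc2)[C@@H]1O | target

## Step count and least certain steps

Total step count: 10. Longest linear sequence: 10 steps (1 → 14); 8 steps from 4.

**Step 3 (key step).**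
- **Risk:** Endo selectivity may erode, because one ketal methyl of 3 points at the diene in the endo approach. Cycloreversion with loss of CO2 may also set in before conversion is complete, since the bridge tolerates only moderate heating.
- **Fallback:** The diene is changed. Setting out from 3, commercial 3,5-dibromo-2H-pyran-2-one, whose lower LUMO should allow a lower temperature and a tighter endo transition state, would give rac-endo-4,7-dibromo-5,6-(isopropylidenedioxy)-2-oxabicyclo[2.2.2]oct-7-en-3-one F1. Palladium-catalysed formate hydrogenolysis (Pd(OAc)2, PPh3, HCO2H, Et3N, DMF, 50 °C) should then remove only the vinylic bromide, because the bridgehead C–Br bond is geometrically closed to oxidative addition. The route is rejoined at 5.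

**Step 4.**
- **Risk:** Separation or throughput on the chiral phase may be insufficient on scale.
- **Fallback:** A classical resolution through covalent diastereomers is used later. Setting out from 5, steps 5 and 6 are run on the racemate, and racemic 9 is esterified at O4 with (S)-O-acetylmandelic acid (DCC, DMAP cat., CH2Cl2, −20 °C). The diastereomeric esters, the (S)-O-acetylmandelate of 9 F2 and the (S)-O-acetylmandelate of the enantiomer of 9 F3, are separated by chromatography or crystallisation, and F2 is identified by X-ray analysis. i-Bu2AlH under the conditions of step 7, in larger excess, then cleaves the mandelate and reduces the methyl ester in one operation. The route is rejoined at 10.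

**Step 5.**
- **Risk:** Methoxide may react further with the product, by anti opening of the vinyl epoxide at C3 or by conjugate addition. E2 loss of HBr from 7 may also compete before the epoxide closes.
- **Fallback:** Hydroxide is used and the ester is formed separately. Setting out from 6, LiOH (2.1 equiv) in THF/H2O at 0 °C should open the lactone and trigger the same closure. The product is then a carboxylate, which is no conjugate acceptor and is slow to open with aqueous hydroxide. Buffering to pH 4–5 gives (3R,4R,5R,6R)-3,4-epoxy-5,6-(isopropylidenedioxy)cyclohex-1-ene-1-carboxylic acid F4, and methylation (MeI, K2CO3, DMF, 0 °C) rejoins the route at 8.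

**Step 10.**
- **Risk:** Regiocontrol may be incomplete, with acylation at O4 through a competing trans-diol tin acetal or at O6. The new O5 benzoate may also migrate to a neighbouring hydroxyl.
- **Fallback:** O4 is masked before the ketal is removed. Setting out from 11, 4-methoxybenzyl trichloroacetimidate with La(OTf)3 (cat.) in toluene would give the 4-O-(4-methoxybenzyl) ether of 11 F5. AcOH/H2O would remove the ketal to give the 4-O-(4-methoxybenzyl) ether of 12 F6. Benzoylation (BzCl, pyridine, CH2Cl2, −20 °C) then has to tell only the equatorial O5 from the shielded pseudoaxial O6, and should give the 4-O-(4-methoxybenzyl) ether of 14 F7, which is the same compound as A1. DDQ in CH2Cl2/pH 7 buffer removes the benzyl-type ether and rejoins the route at 14.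

## Further compounds

F1 | step 3 | rac-endo-4,7-dibromo-5,6-(isopropylidenedioxy)-2-oxabicyclo[2.2.2]oct-7-en-3-one | O=C1O[C@@H]2C(Br)=C[C@@]1(Br)[C@H]1OC(C)(C)O[C@@H]21
F2 | step 4 | (S)-O-acetylmandelate (at O4) of 9 | COC(=O)C1=C[C@@H](OC)[C@@H](OC(=O)[C@@H](OC(C)=O)c2ccccc2)[C@@H]2OC(C)(C)O[C@H]12
F3 | step 4 | (S)-O-acetylmandelate (at O4) of the enantiomer of 9 | COC(=O)C1=C[C@H](OC)[C@H](OC(=O)[C@@H](OC(C)=O)c2ccccc2)[C@H]2OC(C)(C)O[C@@H]12
F4 | step 5 | (3R,4R,5R,6R)-3,4-epoxy-5,6-(isopropylidenedioxy)cyclohex-1-ene-1-carboxylic acid | OC(=O)C1=C[C@H]2O[C@H]2[C@@H]2OC(C)(C)O[C@H]12
F5 | step 10 | 4-O-(4-methoxybenzyl) ether of 11 | O=C(OCC1=C[C@@H](OC)[C@@H](OCc2ccc(OC)cc2)[C@@H]2OC(C)(C)O[C@H]12)c1ccccc1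
F6 | step 10 | 4-O-(4-methoxybenzyl) ether of 12 | O=C(OCC1=C[C@@H](OC)[C@@H](OCc2ccc(OC)cc2)[C@H](O)[C@@H]1O)c1ccccc1
F7 | step 10 | 4-O-(4-methoxybenzyl) ether of 14 | CO[C@@H]1C=C(COC(=O)c2ccccc2)[C@@H](O)[C@@H](OC(=O)c2ccccc2)[C@@H]1OCc1ccc(OC)cc1
A1 | alternative 1 | 4-O-(4-methoxybenzyl) ether of the target | CO[C@@H]1C=C(COC(=O)c2ccccc2)[C@@H](O)[C@@H](OC(=O)c2ccccc2)[C@@H]1OCc1ccc(OC)cc1
A2 | alternative 1 | (Z)-2,7-di-O-benzoyl-5,6-dideoxy-6-iodo-3-O-(4-methoxybenzyl)-4-O-methyl-D-arabino-hept-5-enose | O=C[C@@H](OC(=O)c1ccccc1)[C@H](OCc1ccc(OC)cc1)[C@H](OC)/C=C(\I)COC(=O)c1ccccc1
A3 | alternative 1 | D-arabinose (open-chain form) | O=C[C@@H](O)[C@H](O)[C@H](O)CO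
A4 | alternative 2 | bromobenzene | Brc1ccccc1
A5 | alternative 2 | (1S,2S)-3-bromocyclohexa-3,5-diene-1,2-diol | O[C@H]1C=CC=C(Br)[C@H]1O
A6 | alternative 3 | 2-(benzoyloxymethyl)-4,4-dimethoxycyclohexa-2,5-dien-1-one | O=C1C=CC(OC)(OC)C=C1COC(=O)c1ccccc1
A7 | alternative 3 | 5,6-epoxy-2-(benzoyloxymethyl)-4,4-dimethoxycyclohex-2-en-1-one | O=C1C(COC(=O)c2ccccc2)=CC(OC)(OC)[C@H]2O[C@@H]12
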